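**Plan**

- Cuts: (i) the interflavan C4(upper)–C8(lower) bond, giving a protected epicatechin C4 electrophile and a lower flavan nucleophile; (ii) in the lower unit the C4–C4a bond of ring C, giving an aryloxy-tethered (E)-enal; (iii) C4=Cα (cross-metathesis), O1–C8a (Ullmann etherification) and C2–C3 (alkoxyallylboration).
- Forward: ring-B aldehyde → C2/C3 → O1–C8a aryl ether → enal → ring C closed by C4–C4a → side arm oxidised and esterified → upper unit joined at C8 → global hydrogenolysis.
- Enabling feature: lower C4 is β to the carboxyl carbon of its CH2CO2H arm (the trace of a Michael acceptor). C4a sits in the phloroglucinol-type ring A, ortho to O1 and C5–O and para to C7–O. In the open 3,5-dibenzyloxyphenyl ether both carbons ortho to O1 are equivalent, so only one chroman can form.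
- Stereochemistry: lower C2/C3 come from the (+)-α-pinene-derived (Z)-γ-alkoxyallylborane (syn, i.e. 2,3-cis). Lower C4 is set in the key step (catalyst and substrate matched, 3,4-trans). Upper C2/C3 come from natural (−)-epicatechin. Upper C4 is set by anti attack on the C4 cation (4β).

Key step: step 6

Assumption: 1,3-bis(benzyloxy)-5-iodobenzene (8), allyl methoxymethyl ether and the (2R,5R)-imidazolidinone are treated as purchasable; 8 is otherwise one O-benzylation away from 5-iodoresorcinol.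

**Route**

Step 1
Reactants: 1 (−)-epicatechin
Product: 2 5,7,3',4'-tetra-O-benzyl-(−)-epicatechin
Conditions: BnBr (4.4 equiv), K2CO3, DMF, 0 °C to rt
Reagents that add atoms: benzyl bromide, BrCc1ccccc1
Why: Williamson etherification in which carbonate deprotonates only the four phenols, so the aliphatic 3-OH stays free, and the low temperature is meant to suppress base-induced C2 epimerisation.

Step 2
Reactants: 2 5,7,3',4'-tetra-O-benzyl-(−)-epicatechin
Product: 4 tetra-O-benzyl-4β-(2-ethoxyethoxy)epicatechin, via C4 cation hydroquinonate ion pair 3 (not isolated)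
Conditions: DDQ (2 equiv), 2-ethoxyethanol (5 equiv), CH2Cl2, rt
Reagents that add atoms: 2-ethoxyethanol, CCOCCO
Why: DDQ benzylic oxidation in which hydride abstraction from C4, assisted by the ring-A oxygens, gives the C4 cation as its ion pair 3 with the hydroquinone monoanion of the spent oxidant, which the alcohol should trap anti to the 3-OH (4β) while the counter-ion takes up the proton; this C4 configuration is lost again in step 10 and is not critical.

Step 3
Reactants: 5 3,4-bis(benzyloxy)benzaldehyde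
Product: 7 (1R,2R)-1-[3,4-bis(benzyloxy)phenyl]-2-(methoxymethoxy)but-3-en-1-ol, via diisopinocampheylborinate 6 (not isolated)
Conditions: allyl methoxymethyl ether, s-BuLi, THF, −78 °C; (−)-Ipc2BOMe [from (+)-α-pinene]; BF3·OEt2; then 5, −78 °C to rt; NaOH, H2O2, 0 °C to rt
Reagents that add atoms: allyl methoxymethyl ether [3-(methoxymethoxy)prop-1-ene], C=CCOCOC
Why: Asymmetric γ-alkoxyallylboration through a closed chair-like six-membered transition state, in which the Z geometry of the allylborane gives the syn (threo) C1–OH/C2–OMOM relationship and the isopinocampheyl groups from (+)-α-pinene select the aldehyde face, which should give the (1R,2R) isomer needed for the 2,3-cis lower unit.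

Step 4
Reactants: 7 (1R,2R)-1-[3,4-bis(benzyloxy)phenyl]-2-(methoxymethoxy)but-3-en-1-ol; 8 1,3-bis(benzyloxy)-5-iodobenzene
Product: 9 1,3-bis(benzyloxy)-5-{[(1R,2R)-1-[3,4-bis(benzyloxy)phenyl]-2-(methoxymethoxy)but-3-en-1-yl]oxy}benzene
Conditions: CuI (10 mol %), 3,4,7,8-tetramethyl-1,10-phenanthroline (20 mol %), Cs2CO3, 8 (2 equiv), toluene, 4 Å MS, 110 °C
Reagents that add atoms: none
Why: Ullmann-type copper-catalysed C–O coupling of a secondary alkoxide with an aryl iodide, in which the new O–C bond is made at the aryl carbon (future O1–C8a) and the carbinol C–O bond is never broken, so the configuration at C1 (future C2) should be retained.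

Step 5
Reactants: 9 the aryl ether from step 4
Product: 10 (2E,4R,5R)-5-[3,4-bis(benzyloxy)phenyl]-5-[3,5-bis(benzyloxy)phenoxy]-4-(methoxymethoxy)pent-2-enal
Conditions: crotonaldehyde (5 equiv), second-generation Hoveyda–Grubbs catalyst RuCl2(H2IMes)(=CH-C6H4-2-O-i-Pr) (5 mol %), CH2Cl2, 40 °C
Reagents that add atoms: (E)-crotonaldehyde, C/C=C/C=O
Why: Olefin cross-metathesis of the terminal alkene with an excess of the electron-poor partner crotonaldehyde, in which the conjugated product is expected as the E isomer and propene escapes.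

Step 6
Reactants: 10 the (E)-enal from step 5
Product: 12 2-[(2R,3R,4S)-5,7-bis(benzyloxy)-2-[3,4-bis(benzyloxy)phenyl]-3-(methoxymethoxy)chroman-4-yl]acetaldehyde, via iminium ion 11 (not isolated)
Conditions: (2R,5R)-5-benzyl-2-tert-butyl-3-methylimidazolidin-4-one·CF3CO2H (20 mol %), Et2O, −20 °C to 0 °C; aqueous work-up
Reagents that add atoms: none
Why: Condensation of the enal with the imidazolidinone salt gives iminium ion 11, whose β-carbon C4 is attacked by C4a, the ring-A carbon ortho to the ether oxygen O1 and to the C5 benzyloxy group and para to the C7 benzyloxy group; loss of the C4a proton restores the arene and hydrolysis of the enamine releases 12 and the catalyst. The closest known reaction type is the amine-catalysed intramolecular Friedel–Crafts-type hydroarylation of aryloxy-tethered enals to chroman-4-ylacetaldehydes. Ring C closes in the 6-exo-trig mode (C4a onto C4, the C4=Cα bond exocyclic). The new C4 stereocentre is controlled by the catalyst, whose benzyl group shields one face of the E-iminium so that the (2R,5R) enantiomer should expose the face leading to 4S, and by the substrate, in which an equatorial C2 aryl group and the peri repulsion between C5–OBn and a quasi-equatorial C4 arm together favour the quasi-axial CH2CHO group trans to the 3-oxygen. The step needs C-alkylation by ring A to outrun γ-deprotonation of the iminium ion (a dienamine could expel the aryloxide) and attack by ring B; the intramolecular reaction of the trialkoxy-activated ring at low temperature should secure the first, the much lower nucleophilicity of the catechol diether ring the second, and the equivalence of the two carbons ortho to O1 leaves a single regiochemical outcome.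

Step 7
Reactants: 12 the chroman-4-ylacetaldehyde from step 6
Product: 13 2-[(2R,3R,4S)-5,7-bis(benzyloxy)-2-[3,4-bis(benzyloxy)phenyl]-3-(methoxymethoxy)chroman-4-yl]acetic acid
Conditions: NaClO2, NaH2PO4, 2-methyl-2-butene (large excess), t-BuOH/H2O, 0 °C to rt
Reagents that add atoms: sodium chlorite, [Na+].[O-]Cl=O
Why: Pinnick oxidation of the aldehyde to the acid, in which the alkene scavenger removes HOCl before it can chlorinate electron-rich ring A and no stereocentre is α to the carbonyl group.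

Step 8
Reactants: 13 the acid from step 7
Product: 14 benzyl 2-[(2R,3R,4S)-5,7-bis(benzyloxy)-2-[3,4-bis(benzyloxy)phenyl]-3-(methoxymethoxy)chroman-4-yl]acetate
Conditions: BnBr, K2CO3, DMF, rt
Reagents that add atoms: benzyl bromide, BrCc1ccccc1
Why: SN2 O-alkylation of the carboxylate, which masks the acid as a benzyl ester that leaves together with the benzyl ethers in step 11.

Step 9
Reactants: 14 the benzyl ester from step 8
Product: 15 benzyl 2-[(2R,3R,4S)-5,7-bis(benzyloxy)-2-[3,4-bis(benzyloxy)phenyl]-3-hydroxychroman-4-yl]acetate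
Conditions: ZnBr2 (1 equiv), n-PrSH (2 equiv), CH2Cl2, 0 °C
Reagents that add atoms: none
Why: Lewis-acid-assisted acetal cleavage of the MOM ether, the thiol taking up the methoxymethyl cation before it can alkylate ring A, while benzyl ethers, the benzyl ester and the chroman ring should be inert at 0 °C.

Step 10
Reactants: 15 the 3-hydroxy benzyl ester from step 9; 4 tetra-O-benzyl-4β-(2-ethoxyethoxy)epicatechin
Product: 17 nona-benzyl-protected dimer (benzyl ester of octa-O-benzyl-18), via C4 cation triflate ion pair 16 (not isolated)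
Conditions: TMSOTf (0.2 equiv), CH2Cl2, −78 °C, slow addition of 4 (1.0 equiv) to 15 (1.5 equiv); NaHCO3 quench
Reagents that add atoms: none
Why: Lewis-acid-mediated Friedel–Crafts coupling of flavan-3-ols (SN1 at C4), in which TMSOTf silylates and ionises the 4-alkoxy group of 4 to the C4 cation triflate 16, C8 of 15 (between O1 and the 7-benzyloxy group, the established nucleophilic site of benzylated flavan-3-ols) attacks it with return of the silyl triflate, and the new upper C4 stereocentre should be set 4β (4R) by approach anti to the quasi-axial 3-OH of the 2,3-cis half-chair cation.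

Step 11
Reactants: 17 the nona-benzyl-protected dimer
Product: 18 (−)-epicatechin-(4β→8)-4β-carboxymethyl-(−)-epicatechin (CNP0190976.1)
Conditions: H2 (1 atm), Pd(OH)2/C, THF/MeOH/H2O, rt
Reagents that add atoms: none
Why: Catalytic hydrogenolysis of the eight benzyl ethers and the benzyl ester under neutral conditions, which are known to leave the interflavan C–C bond and the cyclic benzylic C2–O1 bonds of procyanidins intact.

**Compound list**

1 | (−)-epicatechin, (2R,3R)-2-(3,4-dihydroxyphenyl)chroman-3,5,7-triol | C1c2c(O)cc(O)cc2O[C@H](c2ccc(O)c(O)c2)[C@@H]1O | starting material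
2 | (2R,3R)-5,7-bis(benzyloxy)-2-[3,4-bis(benzyloxy)phenyl]chroman-3-ol | C1c2c(OCc3ccccc3)cc(OCc3ccccc3)cc2O[C@H](c2ccc(OCc3ccccc3)c(OCc3ccccc3)c2)[C@@H]1O | intermediate
3 | (2R,3R)-5,7-bis(benzyloxy)-2-[3,4-bis(benzyloxy)phenyl]-3-hydroxychroman-4-ylium 2,3-dichloro-5,6-dicyano-4-hydroxyphenolate (C4 benzylic cation paired with the hydroquinone monoanion of spent DDQ, formed in the flask) | [CH+]1c2c(OCc3ccccc3)cc(OCc3ccccc3)cc2O[C@H](c2ccc(OCc3ccccc3)c(OCc3ccccc3)c2)[C@@H]1O.[O-]c1c(Cl)c(Cl)c(O)c(C#N)c1C#N | intermediate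
4 | (2R,3R,4S)-5,7-bis(benzyloxy)-2-[3,4-bis(benzyloxy)phenyl]-4-(2-ethoxyethoxy)chroman-3-ol | CCOCCO[C@H]1c2c(OCc3ccccc3)cc(OCc3ccccc3)cc2O[C@H](c2ccc(OCc3ccccc3)c(OCc3ccccc3)c2)[C@@H]1O | intermediate
5 | 3,4-bis(benzyloxy)benzaldehyde | O=Cc1ccc(OCc2ccccc2)c(OCc2ccccc2)c1 | starting material
6 | O-diisopinocampheylboryl derivative (borinate) of 7, formed in the flask | B(O[C@H](c1ccc(OCc2ccccc2)c(OCc2ccccc2)c1)[C@@H](C=C)OCOC)([C@@H]1C[C@@H]2C[C@H]([C@H]1C)C2(C)C)[C@@H]1C[C@@H]2C[C@H]([C@H]1C)C2(C)C | intermediate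
7 | (1R,2R)-1-[3,4-bis(benzyloxy)phenyl]-2-(methoxymethoxy)but-3-en-1-ol | O[C@H](c1ccc(OCc2ccccc2)c(OCc2ccccc2)c1)[C@@H](C=C)OCOC | intermediate
8 | 1,3-bis(benzyloxy)-5-iodobenzene | Ic1cc(OCc2ccccc2)cc(OCc2ccccc2)c1 | starting material
9 | 1,3-bis(benzyloxy)-5-{[(1R,2R)-1-[3,4-bis(benzyloxy)phenyl]-2-(methoxymethoxy)but-3-en-1-yl]oxy}benzene | c1c(OCc2ccccc2)cc(OCc2ccccc2)cc1O[C@H](c1ccc(OCc2ccccc2)c(OCc2ccccc2)c1)[C@@H](C=C)OCOC | intermediate
10 | (2E,4R,5R)-5-[3,4-bis(benzyloxy)phenyl]-5-[3,5-bis(benzyloxy)phenoxy]-4-(methoxymethoxy)pent-2-enal | c1c(OCc2ccccc2)cc(OCc2ccccc2)cc1O[C@H](c1ccc(OCc2ccccc2)c(OCc2ccccc2)c1)[C@@H](/C=C/C=O)OCOC | intermediate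
11 | iminium trifluoroacetate from 10 and (2R,5R)-5-benzyl-2-tert-butyl-3-methylimidazolidin-4-one, formed in the flask | CN1C(=O)[C@@H](Cc2ccccc2)[N+](=C/C=C/[C@@H](OCOC)[C@H](Oc2cc(OCc3ccccc3)cc(OCc3ccccc3)c2)c2ccc(OCc3ccccc3)c(OCc3ccccc3)c2)[C@H]1C(C)(C)C.[O-]C(=O)C(F)(F)F | intermediate
12 | 2-[(2R,3R,4S)-5,7-bis(benzyloxy)-2-[3,4-bis(benzyloxy)phenyl]-3-(methoxymethoxy)chroman-4-yl]acetaldehyde | O=CC[C@H]1c2c(OCc3ccccc3)cc(OCc3ccccc3)cc2O[C@H](c2ccc(OCc3ccccc3)c(OCc3ccccc3)c2)[C@@H]1OCOC | intermediate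
13 | 2-[(2R,3R,4S)-5,7-bis(benzyloxy)-2-[3,4-bis(benzyloxy)phenyl]-3-(methoxymethoxy)chroman-4-yl]acetic acid | O=C(O)C[C@H]1c2c(OCc3ccccc3)cc(OCc3ccccc3)cc2O[C@H](c2ccc(OCc3ccccc3)c(OCc3ccccc3)c2)[C@@H]1OCOC | intermediate
14 | benzyl 2-[(2R,3R,4S)-5,7-bis(benzyloxy)-2-[3,4-bis(benzyloxy)phenyl]-3-(methoxymethoxy)chroman-4-yl]acetate | O=C(OCc3ccccc3)C[C@H]1c2c(OCc3ccccc3)cc(OCc3ccccc3)cc2O[C@H](c2ccc(OCc3ccccc3)c(OCc3ccccc3)c2)[C@@H]1OCOC | intermediate
15 | benzyl 2-[(2R,3R,4S)-5,7-bis(benzyloxy)-2-[3,4-bis(benzyloxy)phenyl]-3-hydroxychroman-4-yl]acetate | O=C(OCc3ccccc3)C[C@H]1c2c(OCc3ccccc3)cc(OCc3ccccc3)cc2O[C@H](c2ccc(OCc3ccccc3)c(OCc3ccccc3)c2)[C@@H]1O | intermediate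
16 | (2R,3R)-5,7-bis(benzyloxy)-2-[3,4-bis(benzyloxy)phenyl]-3-hydroxychroman-4-ylium trifluoromethanesulfonate (C4 benzylic cation paired with triflate, formed in the flask) | [CH+]1c2c(OCc3ccccc3)cc(OCc3ccccc3)cc2O[C@H](c2ccc(OCc3ccccc3)c(OCc3ccccc3)c2)[C@@H]1O.[O-]S(=O)(=O)C(F)(F)F | intermediate
17 | benzyl 2-[(2R,3R,4S)-5,7-bis(benzyloxy)-8-[(2R,3R,4R)-5,7-bis(benzyloxy)-2-[3,4-bis(benzyloxy)phenyl]-3-hydroxychroman-4-yl]-2-[3,4-bis(benzyloxy)phenyl]-3-hydroxychroman-4-yl]acetate | O=C(OCc5ccccc5)C[C@H]1c2c(OCc5ccccc5)cc(OCc5ccccc5)c([C@H]3c4c(OCc5ccccc5)cc(OCc5ccccc5)cc4O[C@H](c4ccc(OCc5ccccc5)c(OCc5ccccc5)c4)[C@@H]3O)c2O[C@H](c2ccc(OCc5ccccc5)c(OCc5ccccc5)c2)[C@@H]1O | intermediate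
18 | 2-[(2R,3R,4S)-2-(3,4-dihydroxyphenyl)-8-[(2R,3R,4R)-2-(3,4-dihydroxyphenyl)-3,5,7-trihydroxychroman-4-yl]-3,5,7-trihydroxychroman-4-yl]acetic acid | O=C(O)C[C@H]1c2c(O)cc(O)c([C@H]3c4c(O)cc(O)cc4O[C@H](c4ccc(O)c(O)c4)[C@@H]3O)c2O[C@H](c2ccc(O)c(O)c2)[C@@H]1O | target

**Totals and risks**

Total step count: 11. Longest linear sequence: 9 steps (steps 3 to 11, from 5 to 18).

Steps most likely to fail:

1. Step 6 (ring closure). The iminium ion may be deprotonated at the γ-position to a dienamine that expels the aryloxide, or the facial selectivity at C4 may be poor if catalyst and substrate preferences prove mismatched. The fallback changes the acceptor to a doubly activated one that needs no amine; it sets out from 9 and returns at 14. Lemieux–Johnson cleavage of the vinyl group of 9 (OsO4 cat., NaIO4, 2,6-lutidine, dioxane/H2O) should give (2S,3R)-3-[3,4-bis(benzyloxy)phenyl]-3-[3,5-bis(benzyloxy)phenoxy]-2-(methoxymethoxy)propanal F1. Knoevenagel condensation of F1 with Meldrum's acid (pyrrolidinium acetate cat., benzene, rt) should give the alkylidene Meldrum's acid 5-[(2R,3R)-3-[3,4-bis(benzyloxy)phenyl]-3-[3,5-bis(benzyloxy)phenoxy]-2-(methoxymethoxy)propylidene]-2,2-dimethyl-1,3-dioxane-4,6-dione F2. With Sc(OTf)3 (cat.) in CH2Cl2 at low temperature, F2 should undergo the same 6-exo Friedel–Crafts conjugate addition of C4a to C4 under substrate control alone (3,4-trans), giving the chroman-4-yl Meldrum's acid 5-[(2R,3R,4S)-5,7-bis(benzyloxy)-2-[3,4-bis(benzyloxy)phenyl]-3-(methoxymethoxy)chroman-4-yl]-2,2-dimethyl-1,3-dioxane-4,6-dione F3. Heating F3 with benzyl alcohol in toluene should open the dioxanedione with loss of acetone and CO2 and give benzyl ester 14, so that steps 7 and 8 are skipped.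

2. Step 4 (O-arylation). C–O bond formation at the hindered secondary benzylic alkoxide may be slow, so that oxidation of the alcohol or reduction of the aryl iodide takes over. The fallback replaces copper catalysis by nucleophilic aromatic substitution; it sets out from 7 and returns at 9. 1,3,5-Trifluorobenzene with sodium benzyloxide (BnOH, NaH, 2 equiv, NMP, 80–100 °C) should give 1,3-bis(benzyloxy)-5-fluorobenzene F4. The potassium alkoxide of 7 (KN(SiMe3)2, THF/DMF, 60–80 °C) should then displace fluoride from F4, whose two meta-alkoxy groups do not deactivate the ipso carbon. The carbinol C–O bond is again untouched, so 9 should form with retention.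

3. Step 10 (interflavan coupling). The C4 cation may be captured by ring A of a second molecule of 4 or of product 17 (self-condensation and over-alkylation), or by C6 instead of C8 of 15. The fallback blocks the nucleophilic site of the electrophile; it sets out from 2 and returns at 18. NBS (CH2Cl2, −78 °C) should brominate C8 of 2 to give (2R,3R)-5,7-bis(benzyloxy)-2-[3,4-bis(benzyloxy)phenyl]-8-bromochroman-3-ol F5. DDQ and 2-ethoxyethanol, as in step 2, should give the capped electrophile (2R,3R,4S)-5,7-bis(benzyloxy)-2-[3,4-bis(benzyloxy)phenyl]-8-bromo-4-(2-ethoxyethoxy)chroman-3-ol F6. F6 cannot condense with itself and can be used in excess over 15 with TMSOTf, giving the 8-bromo analogue of 17 (bromine on C8 of the upper unit) F7. Hydrogenolysis of F7 under the conditions of step 11 with Et3N added should remove the aryl bromide together with the benzyl groups and give 18.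

**Further compounds**

F1 | step 6 | (2S,3R)-3-[3,4-bis(benzyloxy)phenyl]-3-[3,5-bis(benzyloxy)phenoxy]-2-(methoxymethoxy)propanal | c1c(OCc2ccccc2)cc(OCc2ccccc2)cc1O[C@H](c1ccc(OCc2ccccc2)c(OCc2ccccc2)c1)[C@@H](C=O)OCOC
F2 | step 6 | 5-[(2R,3R)-3-[3,4-bis(benzyloxy)phenyl]-3-[3,5-bis(benzyloxy)phenoxy]-2-(methoxymethoxy)propylidene]-2,2-dimethyl-1,3-dioxane-4,6-dione | CC1(C)OC(=O)C(=C[C@@H](OCOC)[C@H](Oc2cc(OCc3ccccc3)cc(OCc3ccccc3)c2)c2ccc(OCc3ccccc3)c(OCc3ccccc3)c2)C(=O)O1
F3 | step 6 | 5-[(2R,3R,4S)-5,7-bis(benzyloxy)-2-[3,4-bis(benzyloxy)phenyl]-3-(methoxymethoxy)chroman-4-yl]-2,2-dimethyl-1,3-dioxane-4,6-dione | CC1(C)OC(=O)C(C(=O)O1)[C@H]1c2c(OCc3ccccc3)cc(OCc3ccccc3)cc2O[C@H](c2ccc(OCc3ccccc3)c(OCc3ccccc3)c2)[C@@H]1OCOC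
F4 | step 4 | 1,3-bis(benzyloxy)-5-fluorobenzene | Fc1cc(OCc2ccccc2)cc(OCc2ccccc2)c1
F5 | step 10 | (2R,3R)-5,7-bis(benzyloxy)-2-[3,4-bis(benzyloxy)phenyl]-8-bromochroman-3-ol | C1c2c(OCc3ccccc3)cc(OCc3ccccc3)c(Br)c2O[C@H](c2ccc(OCc3ccccc3)c(OCc3ccccc3)c2)[C@@H]1O
F6 | step 10 | (2R,3R,4S)-5,7-bis(benzyloxy)-2-[3,4-bis(benzyloxy)phenyl]-8-bromo-4-(2-ethoxyethoxy)chroman-3-ol | CCOCCO[C@H]1c2c(OCc3ccccc3)cc(OCc3ccccc3)c(Br)c2O[C@H](c2ccc(OCc3ccccc3)c(OCc3ccccc3)c2)[C@@H]1O
F7 | step 10 | 8-bromo analogue of 17 (bromine on C8 of the upper flavan unit) | O=C(OCc5ccccc5)C[C@H]1c2c(OCc5ccccc5)cc(OCc5ccccc5)c([C@H]3c4c(OCc5ccccc5)cc(OCc5ccccc5)c(Br)c4O[C@H](c4ccc(OCc5ccccc5)c(OCc5ccccc5)c4)[C@@H]3O)c2O[C@H](c2ccc(OCc5ccccc5)c(OCc5ccccc5)c2)[C@@H]1O
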